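**Plan**

- Retrosynthesis: the four phenol O–CH2OCH3 bonds are cut first, then the two trisubstituted C=C bonds of the prenyl groups (each back to a terminal allyl C=C), then the bond from the carbonyl carbon to ring B C1 (aryllithium plus aldehyde, then oxidation), and last the aryl–allyl bonds at ring A C2 and ring B C3.
- Enabling feature: both prenyl groups are ArCH2–CH=C(CH3)2 units at flanked carbons, ring A C2 (between the carbonyl-bearing C1 and the C3 hydroxyl) and ring B C3 (between the C2 and C4 hydroxyls). Prenyl-metal reagents scramble between alpha and gamma attack at such sites, whereas an allyl group installs unambiguously and then needs only its terminal CH2 exchanged for C(CH3)2.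
- Forward: the ring A aldehyde (MOM protection, allyl Stille coupling) and the ring B bromide (tris-MOM ether, ortho-lithiation/allylation, bromination) are joined by bromine–lithium exchange and 1,2-addition. Oxidation gives the diallyl benzophenone, one double cross-metathesis with 2-methylbut-2-ene makes both prenyl groups, and mild acid removes the MOM groups. No ring is formed; both benzene rings come from the starting materials.
- Stereochemistry: the target has no stereocentre and no stereogenic alkene; the only stereocentre on the way (the racemic carbinol of step 6) is erased by the oxidation of step 7.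

Key step: step 8

**Route**

Step 1
Reactants: 1 2-bromo-3-hydroxybenzaldehyde
Product: 2 2-bromo-3-(methoxymethoxy)benzaldehyde
Conditions: MOMCl, i-Pr2NEt, CH2Cl2, 0 °C to rt
Reagents that add atoms: chloromethyl methyl ether (MOMCl), COCCl
Why: O-alkylation of the phenol with the reactive alpha-chloro ether under amine base (MOM protection) should proceed cleanly, the aldehyde being inert under these conditions.

Step 2
Reactants: 2 2-bromo-3-(methoxymethoxy)benzaldehyde; 3 allyltributylstannane
Product: 4 2-allyl-3-(methoxymethoxy)benzaldehyde
Conditions: Pd(PPh3)4 (5 mol %), toluene, 100 °C, degassed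
Reagents that add atoms: allyltributylstannane 3, C=CC[Sn](CCCC)(CCCC)CCCC
Why: Stille cross-coupling, in which zerovalent palladium inserts into the C–Br bond activated by the ortho formyl group, the allyl group is transferred from tin and reductive elimination forms the aryl–allyl bond; allylstannanes do not add to aldehydes without a Lewis acid.

Step 3
Reactants: 5 phloroglucinol
Product: 6 1,3,5-tris(methoxymethoxy)benzene
Conditions: MOMCl (3.6 equiv), i-Pr2NEt, CH2Cl2, 0 °C to rt
Reagents that add atoms: chloromethyl methyl ether (MOMCl), COCCl
Why: threefold MOM protection by O-alkylation, the hard alpha-chloro ether favouring O- over C-alkylation of the phloroglucinol phenoxide.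

Step 4
Reactants: 6 1,3,5-tris(methoxymethoxy)benzene; 7 allyl bromide
Product: 9 2-allyl-1,3,5-tris(methoxymethoxy)benzene, via 2,4,6-tris(methoxymethoxy)phenyllithium 8 (not isolated)
Conditions: n-BuLi (1.05 equiv), THF, 0 °C; then allyl bromide, −78 °C to rt
Reagents that add atoms: allyl bromide 7, C=CCBr
Why: directed ortho-metalation at a ring carbon flanked by two chelating MOM ethers (all three ring CH positions are equivalent), then alkylation of the aryllithium with allyl bromide, where SN2 and SN2′ attack give the same product.

Step 5
Reactants: 9 2-allyl-1,3,5-tris(methoxymethoxy)benzene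
Product: 10 1-allyl-3-bromo-2,4,6-tris(methoxymethoxy)benzene
Conditions: NBS (1.0 equiv), CH2Cl2, −20 to 0 °C, dark
Reagents that add atoms: N-bromosuccinimide, O=C1CCC(=O)N1Br
Why: electrophilic aromatic bromination of a trialkoxyarene, which is far faster than attack on the terminal alkene; the two free ring positions are equivalent, so one monobromide should form, and one equivalent of reagent at low temperature limits dibromination.

Step 6
Reactants: 10 1-allyl-3-bromo-2,4,6-tris(methoxymethoxy)benzene; 4 2-allyl-3-(methoxymethoxy)benzaldehyde
Product: 13 racemic [2-allyl-3-(methoxymethoxy)phenyl][3-allyl-2,4,6-tris(methoxymethoxy)phenyl]methanol, via 3-allyl-2,4,6-tris(methoxymethoxy)phenyllithium 11 (not isolated), via lithium [2-allyl-3-(methoxymethoxy)phenyl][3-allyl-2,4,6-tris(methoxymethoxy)phenyl]methanolate 12 (not isolated)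
Conditions: n-BuLi (1.05 equiv), THF, −78 °C, 15 min; then 4 in THF, −78 to −20 °C; H2O quench
Reagents that add atoms: none
Why: bromine–lithium exchange at −78 °C is faster than removal of the benzylic–allylic protons that direct deprotonation with n-BuLi would endanger, and the MOM-chelated aryllithium then undergoes 1,2-addition to the aldehyde; the carbinol stereocentre forms racemic and is removed in step 7.

Step 7
Reactants: 13 racemic [2-allyl-3-(methoxymethoxy)phenyl][3-allyl-2,4,6-tris(methoxymethoxy)phenyl]methanol
Product: 14 [2-allyl-3-(methoxymethoxy)phenyl][3-allyl-2,4,6-tris(methoxymethoxy)phenyl]methanone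
Conditions: Dess–Martin periodinane, pyridine, CH2Cl2, 0 °C to rt
Reagents that add atoms: none
Why: Dess–Martin oxidation of a doubly benzylic secondary alcohol to the diaryl ketone under buffered, non-acidic conditions that should prevent ionisation of the electron-rich carbinol and leave the terminal alkenes and MOM ethers untouched.

Step 8
Reactants: 14 [2-allyl-3-(methoxymethoxy)phenyl][3-allyl-2,4,6-tris(methoxymethoxy)phenyl]methanone; 15 2-methylbut-2-ene
Product: 16 cudraphenone D tetrakis(methoxymethyl) ether, [3-(methoxymethoxy)-2-(3-methylbut-2-enyl)phenyl][2,4,6-tris(methoxymethoxy)-3-(3-methylbut-2-enyl)phenyl]methanone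
Conditions: second-generation Grubbs catalyst (H2IMes)(PCy3)Cl2Ru=CHPh (10 mol %), 2-methylbut-2-ene/CH2Cl2 (large excess of the alkene as cosolvent), 40 °C, sealed vessel
Reagents that add atoms: 2-methylbut-2-ene 15, CC=C(C)C
Why: After loss of PCy3 the ruthenium alkylidene adds [2+2] to each terminal allyl C=C, and cycloreversion of the ruthenacyclobutane expels the terminal CH2 (ultimately as propene) and leaves a Ru=CH–CH2Ar alkylidene, which takes up 2-methylbut-2-ene through a second metallacycle and releases the ArCH2–CH=C(CH3)2 unit. The closest known reaction type is the cross-metathesis of allylarenes with 2-methylbut-2-ene to give prenylarenes, run here at two sites of one molecule. No ring closes and no stereocentre or stereogenic alkene arises, because each new C=C carries two identical methyl groups. The step needs cross- over homo-metathesis at both sites: the trisubstituted partner in large excess does not homodimerise, volatile propene leaves the solution, and any crotyl intermediate or allylarene homodimer re-enters the cycle and should converge on the prenyl product. It also needs the allyl C=C bonds not to migrate into conjugation and the two allyl groups not to ring-close: all four phenols are masked as MOM ethers so that no free phenol promotes ruthenium hydride formation, and the allyl groups sit on different rings (ring A C2 and ring B C3), so ring closure would demand a strained ten-membered ring bridging both arenes.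

Step 9
Reactants: 16 cudraphenone D tetrakis(methoxymethyl) ether
Product: 17 cudraphenone D
Conditions: HCl (ca. 1 M in MeOH), rt
Reagents that add atoms: none
Why: acid-catalysed transacetalisation of the four aryl MOM ethers to methanol (the two flanking the ketone should go first through hydrogen-bond assistance), with dilute acid at room temperature chosen so that the freed ortho-prenylphenols are not driven on to 2,2-dimethylchromans.

**Compound list**

1 | 2-bromo-3-hydroxybenzaldehyde | O=Cc1cccc(O)c1Br | starting material
2 | 2-bromo-3-(methoxymethoxy)benzaldehyde | COCOc1cccc(C=O)c1Br | intermediate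
3 | allyltributylstannane | C=CC[Sn](CCCC)(CCCC)CCCC | starting material
4 | 2-allyl-3-(methoxymethoxy)benzaldehyde | C=CCc1c(OCOC)cccc1C=O | intermediate
5 | phloroglucinol | Oc1cc(O)cc(O)c1 | starting material
6 | 1,3,5-tris(methoxymethoxy)benzene | COCOc1cc(OCOC)cc(OCOC)c1 | intermediate
7 | allyl bromide | C=CCBr | starting material
8 | 2,4,6-tris(methoxymethoxy)phenyllithium (formed in the flask, step 4) | [Li]c1c(OCOC)cc(OCOC)cc1OCOC | intermediate
9 | 2-allyl-1,3,5-tris(methoxymethoxy)benzene | C=CCc1c(OCOC)cc(OCOC)cc1OCOC | intermediate
10 | 1-allyl-3-bromo-2,4,6-tris(methoxymethoxy)benzene | C=CCc1c(OCOC)cc(OCOC)c(Br)c1OCOC | intermediate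
11 | 3-allyl-2,4,6-tris(methoxymethoxy)phenyllithium (formed in the flask, step 6) | [Li]c1c(OCOC)cc(OCOC)c(CC=C)c1OCOC | intermediate
12 | lithium [2-allyl-3-(methoxymethoxy)phenyl][3-allyl-2,4,6-tris(methoxymethoxy)phenyl]methanolate (formed in the flask, step 6) | [Li]OC(c1cccc(OCOC)c1CC=C)c1c(OCOC)cc(OCOC)c(CC=C)c1OCOC | intermediate
13 | racemic [2-allyl-3-(methoxymethoxy)phenyl][3-allyl-2,4,6-tris(methoxymethoxy)phenyl]methanol | OC(c1cccc(OCOC)c1CC=C)c1c(OCOC)cc(OCOC)c(CC=C)c1OCOC | intermediate
14 | [2-allyl-3-(methoxymethoxy)phenyl][3-allyl-2,4,6-tris(methoxymethoxy)phenyl]methanone | C=CCc1c(OCOC)cccc1C(=O)c1c(OCOC)cc(OCOC)c(CC=C)c1OCOC | intermediate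
15 | 2-methylbut-2-ene | CC=C(C)C | starting material
16 | cudraphenone D tetrakis(methoxymethyl) ether | CC(C)=CCc1c(OCOC)cccc1C(=O)c1c(OCOC)cc(OCOC)c(CC=C(C)C)c1OCOC | intermediate
17 | cudraphenone D | CC(C)=CCc1c(O)cccc1C(=O)c1c(O)cc(O)c(CC=C(C)C)c1O | target

**Step count**

Total: 9 steps. Longest linear sequence: 7 steps (phloroglucinol 5 through steps 3, 4, 5, 6, 7, 8 and 9).

**Steps most likely to fail, with fallbacks**

Step 6 (union of the two rings). Proton transfer from the benzylic–allylic CH2 of the allyl group to the aryllithium may quench the nucleophile or move the C=C into conjugation. Addition of the doubly flanked aryllithium to the ortho-substituted aldehyde may also be slow. The fallback joins the rings before ring B carries its allyl group; it sets out from 6 and 4 and comes back at 14. Compound 6 is lithiated as in step 4 to the allyl-free aryllithium 8, which is added to 4 at −78 °C. This should give lithium [2-allyl-3-(methoxymethoxy)phenyl][2,4,6-tris(methoxymethoxy)phenyl]methanolate F1 and, after aqueous work-up, racemic [2-allyl-3-(methoxymethoxy)phenyl][2,4,6-tris(methoxymethoxy)phenyl]methanol F2. Oxidation with Dess–Martin periodinane and pyridine should give [2-allyl-3-(methoxymethoxy)phenyl][2,4,6-tris(methoxymethoxy)phenyl]methanone F3. N-Bromosuccinimide (1 equiv, CH2Cl2, 0 °C) is expected to brominate the much more electron-rich ring B at C3 (C3 and C5 are equivalent) to [2-allyl-3-(methoxymethoxy)phenyl][3-bromo-2,4,6-tris(methoxymethoxy)phenyl]methanone F4. A Stille coupling of F4 with 3 (Pd(P(t-Bu)3)2, dioxane, 100 °C) then returns to 14.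

Step 8 (double cross-metathesis). Exchange may stop at one of the two hindered sites and leave mixed allyl, crotyl and prenyl material that is hard to separate, or a ruthenium hydride may shift an allyl C=C into conjugation with its ring. The fallback replaces metathesis by oxidative cleavage and Wittig olefination; it sets out from 14 and comes back at 16. Lemieux–Johnson conditions (OsO4 cat., NaIO4, 2,6-lutidine, dioxane/H2O, rt) should dihydroxylate both terminal alkenes to [2-(2,3-dihydroxypropyl)-3-(methoxymethoxy)phenyl][3-(2,3-dihydroxypropyl)-2,4,6-tris(methoxymethoxy)phenyl]methanone F5 (mixture of diastereomers, cleaved in the same flask). Cleavage gives [3-(methoxymethoxy)-2-(2-oxoethyl)phenyl][2,4,6-tris(methoxymethoxy)-3-(2-oxoethyl)phenyl]methanone F6. Double Wittig reaction of F6 with isopropylidenetriphenylphosphorane (from isopropyltriphenylphosphonium iodide and n-BuLi, THF, −78 to 0 °C) should then deliver 16, the hindered diaryl ketone being expected to stay untouched.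

Step 9 (global deprotection). A freed phenol may add under acid catalysis to the neighbouring prenyl C=C and close a 2,2-dimethylchroman, or the less activated MOM ethers may be lost only partly. The fallback removes the MOM groups before the prenyl groups exist; it sets out from 14 and comes back at 17. Treatment of 14 with HCl in MeOH, while the side chains are still allyl groups that cannot give a tertiary cation, should give (2-allyl-3-hydroxyphenyl)(3-allyl-2,4,6-trihydroxyphenyl)methanone F7. Cross-metathesis of F7 with 15 under the conditions of step 8, the catalyst being tolerant of free phenols, would then give 17 directly.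

**Further compounds**

F1 | step 6 | lithium [2-allyl-3-(methoxymethoxy)phenyl][2,4,6-tris(methoxymethoxy)phenyl]methanolate | [Li]OC(c1cccc(OCOC)c1CC=C)c1c(OCOC)cc(OCOC)cc1OCOC
F2 | step 6 | racemic [2-allyl-3-(methoxymethoxy)phenyl][2,4,6-tris(methoxymethoxy)phenyl]methanol | OC(c1cccc(OCOC)c1CC=C)c1c(OCOC)cc(OCOC)cc1OCOC
F3 | step 6 | [2-allyl-3-(methoxymethoxy)phenyl][2,4,6-tris(methoxymethoxy)phenyl]methanone | C=CCc1c(OCOC)cccc1C(=O)c1c(OCOC)cc(OCOC)cc1OCOC
F4 | step 6 | [2-allyl-3-(methoxymethoxy)phenyl][3-bromo-2,4,6-tris(methoxymethoxy)phenyl]methanone | C=CCc1c(OCOC)cccc1C(=O)c1c(OCOC)cc(OCOC)c(Br)c1OCOC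
F5 | step 8 | [2-(2,3-dihydroxypropyl)-3-(methoxymethoxy)phenyl][3-(2,3-dihydroxypropyl)-2,4,6-tris(methoxymethoxy)phenyl]methanone (mixture of diastereomers) | OCC(O)Cc1c(OCOC)cccc1C(=O)c1c(OCOC)cc(OCOC)c(CC(O)CO)c1OCOC
F6 | step 8 | [3-(methoxymethoxy)-2-(2-oxoethyl)phenyl][2,4,6-tris(methoxymethoxy)-3-(2-oxoethyl)phenyl]methanone | O=CCc1c(OCOC)cccc1C(=O)c1c(OCOC)cc(OCOC)c(CC=O)c1OCOC
F7 | step 9 | (2-allyl-3-hydroxyphenyl)(3-allyl-2,4,6-trihydroxyphenyl)methanone | C=CCc1c(O)cccc1C(=O)c1c(O)cc(O)c(CC=C)c1O
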